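Ring A' is disconnected at C1'–C2' and C1'–C6'. The remaining C2'–C6' chain, carrying prenyl groups on C2' and C6', oxygen on C3' and C5' and hydrogen on C4', is a symmetrical diprenylated 1,3-diketone, and C1' is the carbonyl carbon of a benzofuran-2-carboxylate. In one operation the diketone dianion is acylated by the ester and the resulting 1,3,5-triketone undergoes aldol aromatization, so the hindered aryl–benzofuran junction and both prenyl groups arrive without any biaryl coupling. The precursors are 2,12-dimethyltrideca-2,11-diene-6,8-dione, made by two dianion prenylations of pentane-2,4-dione, and methyl 6-methoxybenzofuran-2-carboxylate. The symmetrical resorcinol is then permethylated, and thiolate removes one methyl group per ring.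

Key step: step 4

Remark: ring A' is the fully substituted aryl ring, numbered from C1' (bonded to benzofuran C2). No isolated compound of the route has a stereocentre or a stereogenic double bond, so no configuration has to be set.

Step 1
Reactants: 1 pentane-2,4-dione; 2 1-bromo-3-methylbut-2-ene (prenyl bromide)
Product: 3 8-methylnon-7-ene-2,4-dione
Conditions: LiN(iPr)2 (2.1 equiv), THF, −78→0 °C; 2 (1.0 equiv), −78→0 °C; 1 M HCl, 0 °C
Reagents that add atoms: none
Why: Terminal (γ) alkylation of a β-diketone 1,3-dianion, in which the terminal carbanion, far more nucleophilic than the delocalised central enolate, displaces bromide from the primary allylic carbon of 2 (SN2), while the monoanion left after one alkylation is too weak a nucleophile to react again with the single equivalent of bromide.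

Step 2
Reactants: 3 8-methylnon-7-ene-2,4-dione; 2 1-bromo-3-methylbut-2-ene (prenyl bromide)
Product: 4 2,12-dimethyltrideca-2,11-diene-6,8-dione
Conditions: LiN(iPr)2 (2.1 equiv), THF, −78→0 °C; 2 (1.0 equiv), −78→0 °C; 1 M HCl, 0 °C
Reagents that add atoms: none
Why: Second dianion γ-alkylation, in which LiN(iPr)2 removes the central proton and then, kinetically, a proton of the unsubstituted C1 methyl group rather than of the more hindered C5 methylene (the known methyl-over-methylene preference in the second ionisation of unsymmetrical β-diketones), so that SN2 attack on 2 places the second prenyl group at the opposite terminus and gives the symmetrical diketone.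

Step 3
Reactants: 5 6-methoxy-1-benzofuran-2-carboxylic acid
Product: 6 methyl 6-methoxy-1-benzofuran-2-carboxylate
Conditions: MeOH, H2SO4 (cat.), reflux
Reagents that add atoms: methanol, CO
Why: Fischer esterification driven by methanol as solvent; the benzofuran and the aryl methyl ether are inert to catalytic acid in methanol.

Step 4
Reactants: 4 2,12-dimethyltrideca-2,11-diene-6,8-dione; 6 methyl 6-methoxy-1-benzofuran-2-carboxylate
Product: 9 5-(6-methoxy-1-benzofuran-2-yl)-4,6-bis(3-methylbut-2-en-1-yl)benzene-1,3-diol, via triketone 7 (not isolated), via cyclic aldol 8 (not isolated)
Conditions: 4 (2.1 equiv), LiN(iPr)2 (4.2 equiv), THF, −78→0 °C; 6 (1.0 equiv), −78 °C→rt; then MeOH, aq KOH (1 M), 40 °C, under Ar; 1 M HCl to pH 5, 0 °C; surplus 4 separated by chromatography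
Reagents that add atoms: none
Why: Two equivalents of LiN(iPr)2 per diketone turn 4 into its 1,3-dianion, whose terminal carbanion (the prenyl-bearing future C2') is far more nucleophilic than the central enolate and attacks the ester carbonyl of 6 in a Claisen-type C-acylation, forming C1'–C2' and giving triketone 7; the surplus dianion takes up the acidic proton of 7 so that acyl transfer does not stall. In the aqueous methanolic KOH added to the same flask, the other terminal carbon of the chain (future C6') enolizes and adds to the benzofuranyl ketone in an intramolecular aldol addition, a favoured 6-(enolendo)-exo-trig closure that forms C1'–C6' and ring A' as cyclic aldol 8. E1cB loss of water from 8 and tautomerization of the cyclohexenedione give the resorcinol irreversibly, which pulls the preceding equilibria forward. The closest known reaction types are the ester acylation of β-diketone dianions and the base-induced cyclization of 1,3,5-triketones to 5-substituted resorcinols, the laboratory counterpart of polyketide aromatization. No stereocentre survives, since the centres of 7 and 8 are erased on aromatization. The step needs terminal rather than central or O-acylation, secured by the dianion and by an ester as acyl donor, and ring closure through carbon rather than oxygen (a 4-pyranone is the acid-side product), secured by the basic medium; the symmetry of 4 makes both termini equivalent, so only one triketone can form.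

Step 5
Reactants: 9 5-(6-methoxy-1-benzofuran-2-yl)-4,6-bis(3-methylbut-2-en-1-yl)benzene-1,3-diol
Product: 10 2-[3,5-dimethoxy-2,6-bis(3-methylbut-2-en-1-yl)phenyl]-6-methoxy-1-benzofuran
Conditions: MeI (excess), K2CO3, acetone, reflux
Reagents that add atoms: iodomethane (one methyl group for each of the two phenols), CI
Why: Williamson ether synthesis: both phenoxides formed by K2CO3 are O-methylated by iodomethane in acetone, conditions under which C-methylation of the ring and attack on the prenyl alkenes are not expected.

Step 6
Reactants: 10 2-[3,5-dimethoxy-2,6-bis(3-methylbut-2-en-1-yl)phenyl]-6-methoxy-1-benzofuran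
Product: 11 2-[3-hydroxy-5-methoxy-2,6-bis(3-methylbut-2-en-1-yl)phenyl]-1-benzofuran-6-ol
Conditions: NaSEt (sodium ethanethiolate, 6 equiv), DMF, 130 °C; 1 M HCl to pH 5, 0 °C
Reagents that add atoms: none
Why: Thiolate SN2 O-demethylation of aryl methyl ethers: ethanethiolate attacks the methyl carbon of the benzofuran 6-methoxy group and of one of the two symmetry-equivalent ring A' methoxy groups, and the phenoxide then present on ring A' makes loss of its second methyl group (which would place two negative charges on one ring) much slower, so the reaction should stop at one free phenol per ring while the prenyl alkenes stay untouched by the soft, weakly basic nucleophile.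

Compound list
1 | pentane-2,4-dione | CC(=O)CC(C)=O | starting material
2 | 1-bromo-3-methylbut-2-ene (prenyl bromide) | CC(C)=CCBr | starting material
3 | 8-methylnon-7-ene-2,4-dione | CC(=O)CC(=O)CCC=C(C)C | intermediate
4 | 2,12-dimethyltrideca-2,11-diene-6,8-dione | CC(C)=CCCC(=O)CC(=O)CCC=C(C)C | intermediate
5 | 6-methoxy-1-benzofuran-2-carboxylic acid | COc1ccc2cc(C(=O)O)oc2c1 | starting material
6 | methyl 6-methoxy-1-benzofuran-2-carboxylate | COC(=O)c1cc2ccc(OC)cc2o1 | intermediate
7 | 1-(6-methoxy-1-benzofuran-2-yl)-9-methyl-2-(3-methylbut-2-en-1-yl)dec-8-ene-1,3,5-trione (racemic, drawn as the triketo tautomer; not isolated) | COc1ccc2cc(oc2c1)C(=O)C(CC=C(C)C)C(=O)CC(=O)CCC=C(C)C | intermediate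
8 | 5-hydroxy-5-(6-methoxy-1-benzofuran-2-yl)-4,6-bis(3-methylbut-2-en-1-yl)cyclohexane-1,3-dione (mixture of diastereomers; not isolated) | COc1ccc2cc(oc2c1)C1(O)C(CC=C(C)C)C(=O)CC(=O)C1CC=C(C)C | intermediate
9 | 5-(6-methoxy-1-benzofuran-2-yl)-4,6-bis(3-methylbut-2-en-1-yl)benzene-1,3-diol | COc1ccc2cc(oc2c1)-c1c(CC=C(C)C)c(O)cc(O)c1CC=C(C)C | intermediate
10 | 2-[3,5-dimethoxy-2,6-bis(3-methylbut-2-en-1-yl)phenyl]-6-methoxy-1-benzofuran | COc1ccc2cc(oc2c1)-c1c(CC=C(C)C)c(OC)cc(OC)c1CC=C(C)C | intermediate
11 | 2-[3-hydroxy-5-methoxy-2,6-bis(3-methylbut-2-en-1-yl)phenyl]-1-benzofuran-6-ol (CNP0324103.0) | COc1cc(O)c(CC=C(C)C)c(-c2cc3ccc(O)cc3o2)c1CC=C(C)C | target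

Total step count: 6. Longest linear sequence: 5 steps (1 → 3 → 4 → 9 → 10 → 11, steps 1, 2, 4, 5 and 6).

Steps most likely to fail

Step 4. Acyl transfer may stall, either through proton transfer from the newly formed triketone to unreacted dianion or through slow addition of the hindered secondary carbanion to the ester. Hydroxide may also cleave the triketone by retro-Claisen fragmentation faster than the ring closes. The fallback sets out from 4 and replaces the acylation by an aldol addition followed by oxidation. The dianion of 4 (LiN(iPr)2, 2 equiv, THF, −78 °C) is added to commercial 6-methoxy-1-benzofuran-2-carbaldehyde (COc1ccc2cc(C=O)oc2c1). The alkoxide formed is no proton source, and the product should be the hydroxy diketone 5-[hydroxy(6-methoxy-1-benzofuran-2-yl)methyl]-2,12-dimethyltrideca-2,11-diene-6,8-dione F1 (diastereomer mixture). Oxidation of its activated heteroaryl carbinol with activated MnO2 in CH2Cl2 at room temperature should give triketone 7, which is isolated in this variant. Ring closure of 7 without hydroxide (DBU, toluene, 80 °C, molecular sieves) then comes back to the route at 9.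

Step 6. The two dealkylations may run at different rates: the ring A' ethers, each next to a prenyl group, may lag behind the exposed benzofuran ether. Conditions forcing the slower cleavage could then start to remove the second ring A' methyl group and give mixtures of partly and over-demethylated phenols. The fallback sets out from 9 and desymmetrizes ring A' by alkylation instead of dealkylation. A single O-methylation (MeI 1.0 equiv, K2CO3, acetone, room temperature; unreacted 9 is recycled and any 10 formed is sent to step 6) gives 5-methoxy-3-(6-methoxy-1-benzofuran-2-yl)-2,4-bis(3-methylbut-2-en-1-yl)phenol F2. NaSEt in DMF at about 100 °C then has only the benzofuran methyl ether to cleave, the ring A' methoxy group being shielded from the start by the phenoxide on the same ring, and the sequence comes back at 11.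

Step 2. The second ionisation of 3 may occur in part at the already substituted C5 methylene, or proton exchange between dianion and product enolate may intervene. Either would place both prenyl groups on one terminal carbon or leave 3 unconverted, giving isomeric diketones that are hard to separate from 4. The fallback sets out from 2 and fixes each prenyl group before the diketone is assembled. Ethyl acetate is deprotonated with LiN(iPr)2 (THF, −78 °C) and alkylated with 2 to give ethyl 5-methylhex-4-enoate F3. A crossed Claisen acylation of the methyl group of commercial 6-methylhept-5-en-2-one (CC(=O)CCC=C(C)C) with F3 (NaH, THF, reflux; cold dilute HCl work-up) then comes back at 4.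

Further compounds
F1 | step 4 | 5-[hydroxy(6-methoxy-1-benzofuran-2-yl)methyl]-2,12-dimethyltrideca-2,11-diene-6,8-dione (diastereomer mixture) | COc1ccc2cc(oc2c1)C(O)C(CC=C(C)C)C(=O)CC(=O)CCC=C(C)C
F2 | step 6 | 5-methoxy-3-(6-methoxy-1-benzofuran-2-yl)-2,4-bis(3-methylbut-2-en-1-yl)phenol | COc1cc(O)c(CC=C(C)C)c(-c2cc3ccc(OC)cc3o2)c1CC=C(C)C
F3 | step 2 | ethyl 5-methylhex-4-enoate | CCOC(=O)CCC=C(C)C
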